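In a world of one first-order step there is one time constant: [starting material] decays exponentially, and the logarithm of charged over remaining [starting material] grows in proportion to time. These flasks do not behave that way. Here is the quick number asked for, with its reckoning.

| setting | east | south | north-west | south-west |
|---|---|---|---|---|
| starting material | 80.0 mM | 48.0 mM | 80.0 mM | 80.0 mM |
| free catalyst | 2.40 mM | 2.40 mM | 4.80 mM | 16.0 mM |
| time |  |  |  | 21 h |

| run | time / h | [target] / mM |
|---|---|---|
| east run | 0.84 | 4.46 |
| east run | 1.4 | 6.73 |
| east run | 2.5 | 10.23 |
| east run | 4.2 | 14.78 |
| east run | 7.2 | 19.85 |
| east run | 12 | 24.43 |
| east run | 21 | 26.11 |
| south run | 0.84 | 2.70 |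
| south run | 1.4 | 4.20 |
| south run | 2.5 | 6.72 |
| south run | 4.2 | 9.81 |
| south run | 7.2 | 12.45 |
| south run | 12 | 14.86 |
| south run | 21 | 15.74 |
| north-west run | 0.84 | 8.40 |
| north-west run | 1.4 | 13.60 |
| north-west run | 2.5 | 21.04 |
| north-west run | 4.2 | 28.65 |
| north-west run | 7.2 | 37.00 |
| north-west run | 12 | 42.37 |
| north-west run | 21 | 45.52 |

(each reading ± 0.2 mM)

* order of the initial rate in [starting material], near the charge of the east run, the rate being that where two percent of its starting material are target (one fixed amount of target, the same in the runs compared)
* order of the initial rate in [free catalyst], near the charge of the east run, the rate being that where two percent of its starting material are target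
* target in the south-west run at 21 h, as a share of the starting material charged

- Overall: starting material -> target, with free catalyst as catalyst.
- Constant volume, constant temperature.
- Readings of a species count what is bound in complexes too.
- An order is taken over about fifteen percent of the charge, up and down.

The east run gains 1.68 mM of target between 12 h and 21 h. The north-west run has the same charge of starting material and reads 45.52 mM at 21 h, more than the 26.11 mM of the east run, so the stall follows the catalyst charge and is no equilibrium.

The balance to write is therefore that of the smaller charge, free catalyst. If it decays on its own clock, the step is pseudo-first-order, and the logarithm above equals a rate constant times the time integral of [free catalyst]. At 21 h that logarithm is 0.395 in the east run and 0.842 in the north-west run. The line through them has slope 0.186 /mM: this gain of the logarithm at 21 h per mM of free catalyst charged is the reach. Read from these two runs, the line meets zero at a charge of 0.277 mM of free catalyst.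

For 16.0 mM the logarithm comes to 2.93, so my number is 94.6%. That offset also gives the logarithm at 21 h an order in free catalyst of 1.13 near the east charge, which I take for the initial rate as well, and the first readings of the east and south runs, compared at equal time, give about 0.983 in starting material.

The forecast says 0.95 for the order in starting material, 1 for the order in free catalyst and 92% for the share, on the ground that “the catalyst dies on a clock, independent of turnover”. It shares my clock, but its order in free catalyst and its share differ from mine.

The flask runs by these steps:

    free catalyst + starting material ⇌ catalyst-substrate complex, settled at all times (2.730 /M)
    catalyst-substrate complex → target + free catalyst (13.97 /h)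
    free catalyst → spent catalyst (0.1991 /h)
    free catalyst + impurity → spent catalyst

The south-west run gives 94.5%, with orders 0.89 in starting material and 1.2 in free catalyst. At equal target, the north-west run goes 2.2 times as fast as the east run, more than the charge ratio of 2.00. Applied to the south run, with 48.0 mM of starting material and 2.40 mM of free catalyst, the reach gives 15.7 mM of target at 21 h, and the south run reads 15.74 mM.

The numbers in the tables come from a simulation from invented constants.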